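**Retrosynthetic overview**
- Mollicellin A (28) is opened at the lactone C(acyl)–O bond (seven-membered ring, closed last) to seco-acid 27. The pyranone ring of 27 comes from a Friedel–Crafts/oxa-Michael annulation of diaryl ether phenol 23 with 3,3-dimethylacrylic acid.
- The strategy rests on ring B. Its carbon carrying the diaryl-ether oxygen is flanked by the C–CH3 carbon and by the lactone-oxygen carbon, and lies para to the pyranone-oxygen carbon. This 1,2,4-trioxygenated position is mapped onto the sp3 carbon of 4-aryloxy-3-ethoxy-4-isopropenylcyclobut-2-enone 19, so the crowded C–O bond exists before ring B does.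
- 23 comes from 19 by 4π ring opening and 6π ring closure, which forms ring B and the bond between the ketene carbon and the isopropenyl CH2.
- 19 comes from a [2+2] cycloaddition of an aryloxy(isopropenyl)ketene with ethoxyacetylene. The ketene comes from acid 15, made by SNAr of the dianion of 2-hydroxy-3-methylbut-3-enoic acid on fluoroarene 6. The ether is made on this acyclic alkoxide because a 4-oxidocyclobutenone would ring-open before it could be arylated.
- Ring order: A (from 3,5-difluorotoluene), then the cyclobutenone, then B, then the pyranone, then the seven-membered lactone.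

Key step: step 10

Remark on the chemistry: the target is achiral; compounds 9–19 are racemic at the α-aryloxy carbon, which becomes sp2 in step 10. The formyl group is masked as a dioxolane for steps 9–10 only, because a ketene beside a free ortho-formyl group would close onto it.

Step 1
Reactants: 1 3,5-difluorotoluene
Product: 3 2,6-difluoro-4-methylbenzaldehyde, via 2,6-difluoro-4-methylphenyllithium 2 (not isolated)
Conditions: n-BuLi, THF, −78 °C; DMF; 1 M HCl
Reagents that add atoms: N,N-dimethylformamide, CN(C)C=O
Why: Directed ortho-lithiation removes the most acidic ring hydrogen, the one flanked by both fluorines, and the aryllithium is formylated by DMF.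

Step 2
Reactants: 3 2,6-difluoro-4-methylbenzaldehyde
Product: 4 2-fluoro-6-methoxy-4-methylbenzaldehyde
Conditions: NaOMe (1.05 equiv), MeOH, 0 → 23 °C
Reagents that add atoms: sodium methoxide, C[O-].[Na+]
Why: SNAr of one fluorine ortho to the formyl group; the methoxy group then deactivates the ring toward a second displacement.

Step 3
Reactants: 4 2-fluoro-6-methoxy-4-methylbenzaldehyde
Product: 5 3-bromo-2-fluoro-6-methoxy-4-methylbenzaldehyde
Conditions: NBS, MeCN, 23 → 50 °C
Reagents that add atoms: N-bromosuccinimide, O=C1CCC(=O)N1Br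
Why: Electrophilic aromatic bromination should go para to the methoxy group (between F and CH3), as it does for 3,5-disubstituted anisoles, in preference to the ortho site between OMe and CH3.

Step 4
Reactants: 5 3-bromo-2-fluoro-6-methoxy-4-methylbenzaldehyde
Product: 6 methyl 2-fluoro-3-formyl-4-methoxy-6-methylbenzoate
Conditions: Pd(OAc)2, Xantphos, CO (1 atm), MeOH (10 equiv), Et3N, toluene, 80 °C
Reagents that add atoms: carbon monoxide, [C-]#[O+]; methanol, CO
Why: Palladium-catalysed alkoxycarbonylation of the aryl bromide; the C–F bond and the aldehyde are inert to Pd(0)/CO, and the amine base with limited methanol should not give enough methoxide for SNAr.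

Step 5
Reactants: 7 ethyl glyoxylate; 8 isopropenylmagnesium bromide
Product: 9 ethyl 2-hydroxy-3-methylbut-3-enoate (racemic)
Conditions: THF, −78 °C; aq. NH4Cl
Reagents that add atoms: none
Why: Grignard 1,2-addition to the aldehyde carbonyl, which is far more electrophilic than the ester at −78 °C; the new stereocentre forms as a racemate and is lost later.

Step 6
Reactants: 9 ethyl 2-hydroxy-3-methylbut-3-enoate
Product: 10 2-hydroxy-3-methylbut-3-enoic acid (racemic)
Conditions: LiOH, THF–H2O, 0 → 23 °C; 1 M HCl
Reagents that add atoms: lithium hydroxide, [Li+].[OH-]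
Why: Ester saponification under mild conditions that leave the isolated alkene in place.

Step 7
Reactants: 6 methyl 2-fluoro-3-formyl-4-methoxy-6-methylbenzoate; 10 2-hydroxy-3-methylbut-3-enoic acid
Product: 12 2-[2-formyl-3-methoxy-6-(methoxycarbonyl)-5-methylphenoxy]-3-methylbut-3-enoic acid (racemic), via disodium 3-methyl-2-oxidobut-3-enoate 11 (not isolated)
Conditions: NaH (2.1 equiv), THF–DMF, 0 °C; then 6, 0 → 23 °C; 1 M HCl to pH 3
Reagents that add atoms: none
Why: SNAr of the alkoxide on the fluoride activated by ortho-formyl and ortho-ester groups; using the carboxylate dianion makes the α-hydrogen non-acidic, so neither alkene migration nor aldol attack on the neighbouring formyl group should occur.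

Step 8
Reactants: 12 2-[2-formyl-3-methoxy-6-(methoxycarbonyl)-5-methylphenoxy]-3-methylbut-3-enoic acid
Product: 15 2-[2-(1,3-dioxolan-2-yl)-3-methoxy-6-(methoxycarbonyl)-5-methylphenoxy]-3-methylbut-3-enoic acid (racemic), via trimethylsilyl ester aldehyde 13 (not isolated), via trimethylsilyl ester dioxolane 14 (not isolated)
Conditions: BSA, CH2Cl2, 23 °C; (TMSOCH2)2, TMSOTf (cat.), −78 → −20 °C; pyridine; pH 7 buffer
Reagents that add atoms: 1,2-bis(trimethylsilyloxy)ethane, C[Si](C)(C)OCCO[Si](C)(C)C
Why: Noyori acetalisation under aprotic conditions protects the hindered aldehyde while the acid is carried as its silyl ester, which hydrolyses on work-up, so no Fischer esterification can intervene.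

Step 9
Reactants: 15 2-[2-(1,3-dioxolan-2-yl)-3-methoxy-6-(methoxycarbonyl)-5-methylphenoxy]-3-methylbut-3-enoic acid; 16 ethoxyacetylene
Product: 19 methyl 3-(1,3-dioxolan-2-yl)-2-{[2-ethoxy-4-oxo-1-(prop-1-en-2-yl)cyclobut-2-en-1-yl]oxy}-4-methoxy-6-methylbenzoate (racemic), via acid chloride 17 (not isolated), via aryloxy(isopropenyl)ketene 18 (not isolated)
Conditions: Me2C=C(Cl)NMe2, CH2Cl2, 0 → 23 °C; then slow addition to 16 (3 equiv), Et3N, CH2Cl2, 0 → 23 °C
Reagents that add atoms: none
Why: HCl-free acid chloride formation (Ghosez reagent), dehydrochlorination to the ketene and regiospecific ketene–ynol ether [2+2] cycloaddition (first stage of a Danheiser benzannulation), in which the nucleophilic CH carbon of ethoxyacetylene bonds to the ketene carbonyl carbon and so places OEt next to the quaternary aryloxy carbon.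

Step 10
Reactants: 19 methyl 3-(1,3-dioxolan-2-yl)-2-{[2-ethoxy-4-oxo-1-(prop-1-en-2-yl)cyclobut-2-en-1-yl]oxy}-4-methoxy-6-methylbenzoate
Product: 23 methyl 2-(2-ethoxy-4-hydroxy-6-methylphenoxy)-3-formyl-4-methoxy-6-methylbenzoate, via (Z)-dienylketene 20 (not isolated), via cyclohexa-2,4-dienone 21 (not isolated), via dioxolane phenol 22 (not isolated)
Conditions: toluene (0.05 M), 100 °C; then 1 M HCl, THF, 23 °C
Reagents that add atoms: water, O
Why: Heating should open the cyclobutenone by conrotatory 4π electrocyclic cleavage of the C1–C4 bond to the (Z)-dienylketene 20, whose ketene carbon and isopropenyl CH2 then join by thermal disrotatory 6π electrocyclisation (the one new C–C bond, closing ring B) to dienone 21, which enolises to phenol 22. The closest known reaction type is the Moore ring expansion of 4-alkenyl-4-alkoxycyclobutenones, which is also the second stage of the Danheiser benzannulation. No stereocentre is created, and the racemic C4 centre becomes an sp2 ring carbon. The selectivity needed is torquoselectivity: the oxygen substituent at C4 must rotate outward so that the isopropenyl group ends cis to the ketene, which is the normal preference of lone-pair donors at C4; the regiochemistry (aryloxy carbon between C–CH3 and C–OEt, new OH para to the ether) is fixed by the connectivity of 19. Aromatic Claisen rearrangement of the allylic aryl ether cannot compete because both ortho positions of ring A are substituted, and the ester and dioxolane do not trap ketenes. Dilute acid in the work-up then hydrolyses the dioxolane to the aldehyde.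

Step 11
Reactants: 23 methyl 2-(2-ethoxy-4-hydroxy-6-methylphenoxy)-3-formyl-4-methoxy-6-methylbenzoate; 24 3,3-dimethylacrylic acid
Product: 26 methyl 2-[(7-ethoxy-2,2,5-trimethyl-4-oxochroman-6-yl)oxy]-3-formyl-4-methoxy-6-methylbenzoate, via ortho-acyl phenol 25 (not isolated)
Conditions: P2O5–MsOH (Eaton's reagent), 60 °C; ice-water
Reagents that add atoms: none
Why: Friedel–Crafts acylation by the mixed anhydride of 24, followed by 6-endo-trig oxa-Michael closure (the standard 2,2-dimethylchroman-4-one annulation), should occur at the ring-B carbon ortho to OH, para to OEt and next to CH3, as acylation of orcinol ethers does, because the other site between OH and OEt is screened by the ethyl group that the neighbouring aryloxy forces toward it, while ring A is deactivated by CHO and CO2Me and its formyl group is shielded by two ortho substituents.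

Step 12
Reactants: 26 methyl 2-[(7-ethoxy-2,2,5-trimethyl-4-oxochroman-6-yl)oxy]-3-formyl-4-methoxy-6-methylbenzoate
Product: 27 3-formyl-4-hydroxy-2-[(7-hydroxy-2,2,5-trimethyl-4-oxochroman-6-yl)oxy]-6-methylbenzoic acid
Conditions: BBr3 (8 equiv), CH2Cl2, −78 → 23 °C; H2O
Reagents that add atoms: none
Why: Boron tribromide dealkylation cleaves the aryl methyl and ethyl ethers through their borate complexes and the 2,6-disubstituted methyl benzoate by alkyl–oxygen fission, whereas the diaryl ether and the pyranone oxygen (a vinylogous ester oxygen of low basicity) should persist and the aldehyde returns on hydrolysis.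

Step 13
Reactants: 27 3-formyl-4-hydroxy-2-[(7-hydroxy-2,2,5-trimethyl-4-oxochroman-6-yl)oxy]-6-methylbenzoic acid
Product: 28 mollicellin A
Conditions: DCC, CH2Cl2–THF (0.005 M), 0 → 23 °C
Reagents that add atoms: none
Why: Carbodiimide lactonisation of a 2-(2-hydroxyaryloxy)benzoic acid to the seven-membered depsidone ring, for which only the hydroxyl ortho to the ether oxygen is within reach; base is left out so that this phenol cannot scramble the ether by Smiles rearrangement at the activated ipso carbon of ring A, and the other phenol is tied up by hydrogen bonding to the formyl group.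

**Compound list**
1 | 3,5-difluorotoluene | Cc1cc(F)cc(F)c1 | starting material
2 | 2,6-difluoro-4-methylphenyllithium | [Li]c1c(F)cc(C)cc1F | intermediate
3 | 2,6-difluoro-4-methylbenzaldehyde | Cc1cc(F)c(C=O)c(F)c1 | intermediate
4 | 2-fluoro-6-methoxy-4-methylbenzaldehyde | COc1cc(C)cc(F)c1C=O | intermediate
5 | 3-bromo-2-fluoro-6-methoxy-4-methylbenzaldehyde | COc1cc(C)c(Br)c(F)c1C=O | intermediate
6 | methyl 2-fluoro-3-formyl-4-methoxy-6-methylbenzoate | COC(=O)c1c(C)cc(OC)c(C=O)c1F | intermediate
7 | ethyl glyoxylate | CCOC(=O)C=O | starting material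
8 | isopropenylmagnesium bromide | CC(=C)[Mg]Br | starting material
9 | ethyl 2-hydroxy-3-methylbut-3-enoate (racemic) | CCOC(=O)C(O)C(C)=C | intermediate
10 | 2-hydroxy-3-methylbut-3-enoic acid (racemic) | OC(=O)C(O)C(C)=C | intermediate
11 | disodium 3-methyl-2-oxidobut-3-enoate (racemic) | [Na+].[Na+].[O-]C(C(C)=C)C([O-])=O | intermediate
12 | 2-[2-formyl-3-methoxy-6-(methoxycarbonyl)-5-methylphenoxy]-3-methylbut-3-enoic acid (racemic) | COC(=O)c1c(C)cc(OC)c(C=O)c1OC(C(C)=C)C(O)=O | intermediate
13 | trimethylsilyl 2-[2-formyl-3-methoxy-6-(methoxycarbonyl)-5-methylphenoxy]-3-methylbut-3-enoate (racemic) | COC(=O)c1c(C)cc(OC)c(C=O)c1OC(C(C)=C)C(=O)O[Si](C)(C)C | intermediate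
14 | trimethylsilyl 2-[2-(1,3-dioxolan-2-yl)-3-methoxy-6-(methoxycarbonyl)-5-methylphenoxy]-3-methylbut-3-enoate (racemic) | COC(=O)c1c(C)cc(OC)c(C2OCCO2)c1OC(C(C)=C)C(=O)O[Si](C)(C)C | intermediate
15 | 2-[2-(1,3-dioxolan-2-yl)-3-methoxy-6-(methoxycarbonyl)-5-methylphenoxy]-3-methylbut-3-enoic acid (racemic) | COC(=O)c1c(C)cc(OC)c(C2OCCO2)c1OC(C(C)=C)C(O)=O | intermediate
16 | ethoxyacetylene | CCOC#C | starting material
17 | 2-[2-(1,3-dioxolan-2-yl)-3-methoxy-6-(methoxycarbonyl)-5-methylphenoxy]-3-methylbut-3-enoyl chloride (racemic) | COC(=O)c1c(C)cc(OC)c(C2OCCO2)c1OC(C(C)=C)C(Cl)=O | intermediate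
18 | methyl 3-(1,3-dioxolan-2-yl)-4-methoxy-6-methyl-2-[(3-methyl-1-oxobuta-1,3-dien-2-yl)oxy]benzoate (aryloxy(isopropenyl)ketene) | COC(=O)c1c(C)cc(OC)c(C2OCCO2)c1OC(=C=O)C(C)=C | intermediate
19 | methyl 3-(1,3-dioxolan-2-yl)-2-{[2-ethoxy-4-oxo-1-(prop-1-en-2-yl)cyclobut-2-en-1-yl]oxy}-4-methoxy-6-methylbenzoate (racemic) | COC(=O)c1c(C)cc(OC)c(C2OCCO2)c1OC1(C(C)=C)C(=O)C=C1OCC | intermediate
20 | methyl 3-(1,3-dioxolan-2-yl)-2-{[(3Z)-4-ethoxy-2-methyl-6-oxohexa-1,3,5-trien-3-yl]oxy}-4-methoxy-6-methylbenzoate | COC(=O)c1c(C)cc(OC)c(C2OCCO2)c1O/C(C(C)=C)=C(/C=C=O)OCC | intermediate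
21 | methyl 3-(1,3-dioxolan-2-yl)-2-[(6-ethoxy-2-methyl-4-oxocyclohexa-1,5-dien-1-yl)oxy]-4-methoxy-6-methylbenzoate | COC(=O)c1c(C)cc(OC)c(C2OCCO2)c1OC1=C(C)CC(=O)C=C1OCC | intermediate
22 | methyl 3-(1,3-dioxolan-2-yl)-2-(2-ethoxy-4-hydroxy-6-methylphenoxy)-4-methoxy-6-methylbenzoate | COC(=O)c1c(C)cc(OC)c(C2OCCO2)c1Oc1c(C)cc(O)cc1OCC | intermediate
23 | methyl 2-(2-ethoxy-4-hydroxy-6-methylphenoxy)-3-formyl-4-methoxy-6-methylbenzoate | COC(=O)c1c(C)cc(OC)c(C=O)c1Oc1c(C)cc(O)cc1OCC | intermediate
24 | 3,3-dimethylacrylic acid | CC(C)=CC(=O)O | starting material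
25 | methyl 2-[2-ethoxy-4-hydroxy-6-methyl-5-(3-methylbut-2-enoyl)phenoxy]-3-formyl-4-methoxy-6-methylbenzoate | COC(=O)c1c(C)cc(OC)c(C=O)c1Oc1c(C)c(C(=O)C=C(C)C)c(O)cc1OCC | intermediate
26 | methyl 2-[(7-ethoxy-2,2,5-trimethyl-4-oxochroman-6-yl)oxy]-3-formyl-4-methoxy-6-methylbenzoate | COC(=O)c1c(C)cc(OC)c(C=O)c1Oc1c(C)c2C(=O)CC(C)(C)Oc2cc1OCC | intermediate
27 | 3-formyl-4-hydroxy-2-[(7-hydroxy-2,2,5-trimethyl-4-oxochroman-6-yl)oxy]-6-methylbenzoic acid | OC(=O)c1c(C)cc(O)c(C=O)c1Oc1c(C)c2C(=O)CC(C)(C)Oc2cc1O | intermediate
28 | mollicellin A | Cc1cc(O)c(C=O)c2c1C(=O)Oc1cc3c(c(C)c1O2)C(=O)CC(C)(C)O3 | target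

**Step count**
Total: 13 steps. Longest linear sequence: 11 steps (steps 1–4 and 7–13, from 3,5-difluorotoluene).

**Steps most likely to fail**

Step 11. The acyl group may enter at the other ortho position of the phenol (between OH and OEt), or the protonated formyl group may condense with the electron-rich ring B in the hot acid. The fallback sets out from 23 and delivers the acyl group from the phenolic oxygen under milder conditions. Acylation with 3-methylbut-2-enoyl chloride and Et3N should give the aryl ester methyl 2-{2-ethoxy-6-methyl-4-[(3-methylbut-2-enoyl)oxy]phenoxy}-3-formyl-4-methoxy-6-methylbenzoate F2. A TiCl4-promoted Fries rearrangement in CH2Cl2 should move the acyl group to the ring to give 25, and K2CO3 should close it by oxa-Michael addition, coming back to the route at 26.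

Step 9. The crowded ketene 18 may dimerise, or close to the isomeric 2-aryloxy-3-methylcyclobutenone, faster than the ynol ether intercepts it. The fallback sets out from 15 and generates 18 in the same way through 17, but captures it with the much more nucleophilic 1,1-diethoxyethene. This should give the cyclobutanone ketal methyl 2-{[2,2-diethoxy-4-oxo-1-(prop-1-en-2-yl)cyclobutyl]oxy}-3-(1,3-dioxolan-2-yl)-4-methoxy-6-methylbenzoate F1. β-Elimination of ethanol on basic alumina or with warm Et3N should then give the cyclobutenone, coming back to the route at 19.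

Step 12. Cleavage of the hindered methyl ester may stay incomplete, or bromide may open the 2,2-dimethylpyranone ring under the forcing conditions. The fallback sets out from 23 and changes the order so that no pyranone is present during dealkylation. BBr3 should give 2-(2,4-dihydroxy-6-methylphenoxy)-3-formyl-4-hydroxy-6-methylbenzoic acid F3. DCC under high dilution should lactonise it to the depsidone 3,8-dihydroxy-1,6-dimethyl-11-oxo-11H-dibenzo[b,e][1,4]dioxepine-4-carbaldehyde F4. Annulation of F4 with 24 in Eaton's reagent as the last step comes back to the route at 28.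

Further compounds
F1 | step 9 | methyl 2-{[2,2-diethoxy-4-oxo-1-(prop-1-en-2-yl)cyclobutyl]oxy}-3-(1,3-dioxolan-2-yl)-4-methoxy-6-methylbenzoate (racemic) | COC(=O)c1c(C)cc(OC)c(C2OCCO2)c1OC1(C(C)=C)C(=O)CC1(OCC)OCC
F2 | step 11 | methyl 2-{2-ethoxy-6-methyl-4-[(3-methylbut-2-enoyl)oxy]phenoxy}-3-formyl-4-methoxy-6-methylbenzoate | COC(=O)c1c(C)cc(OC)c(C=O)c1Oc1c(C)cc(OC(=O)C=C(C)C)cc1OCC
F3 | step 12 | 2-(2,4-dihydroxy-6-methylphenoxy)-3-formyl-4-hydroxy-6-methylbenzoic acid | OC(=O)c1c(C)cc(O)c(C=O)c1Oc1c(C)cc(O)cc1O
F4 | step 12 | 3,8-dihydroxy-1,6-dimethyl-11-oxo-11H-dibenzo[b,e][1,4]dioxepine-4-carbaldehyde | Cc1cc(O)c(C=O)c2c1C(=O)Oc1cc(O)cc(C)c1O2
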